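## Retrosynthetic overview

1. The target is (2S)-naringenin carrying three C-prenyl groups (C6, C8, C3′). No ring is built: the chromanone core and the C2 stereocentre are bought intact in (2S)-naringenin.
2. Each aryl–prenyl unit is disconnected to aryl–allyl (olefin cross-metathesis with 2-methyl-2-butene), and each Ar–CH2 bond to Ar–I plus an allyl sulfone (photoredox radical allylation, three bonds in one operation).
3. The three C–I handles come from one electrophilic tri-iodination: C6 and C8 on the phloroglucinol A-ring, C3′ ortho to the 4′-OH.
4. Allyl is installed rather than prenyl because the tertiary (α,α-dimethylallyl) sulfone needed for direct radical prenylation isomerises by sulfonyl-radical 1,3-shift to the unreactive prenyl sulfone.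

Assumption: (2S)-naringenin is purchased as the natural laevorotatory enantiomer in ≥98% ee, checked once by chiral HPLC on receipt.

## Route

**Step 1**
Reactants: 1, (2S)-naringenin; 2, N-iodosuccinimide
Product: 3, (2S)-5,7-dihydroxy-2-(4-hydroxy-3-iodophenyl)-6,8-diiodochroman-4-one (3′,6,8-triiodonaringenin)
Conditions: NIS (2.05 equiv), MeCN, 0 °C, dark; then NIS (1.0 equiv), TFA (0.3 equiv), 0 °C → rt
Reagents that add atoms: N-iodosuccinimide, O=C1CCC(=O)N1I (three I)
Why: Electrophilic aromatic iodination: the doubly activated A-ring takes the first two iodines at C6 and C8, and the acid-activated third equivalent goes ortho to the 4′-OH (para blocked, first iodine retards a second); the non-basic medium avoids chalcone ring-opening, so C2 stays (S) and no new stereocentre is formed.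

**Step 2**
Reactants: 3, 3′,6,8-triiodonaringenin; 4, allyl phenyl sulfone
Product: 5, (2S)-6,8-diallyl-2-(3-allyl-4-hydroxyphenyl)-5,7-dihydroxychroman-4-one (3′,6,8-triallylnaringenin)
Conditions: 4CzIPN (3 mol %), (TMS)3SiNH(1-adamantyl) (4 equiv), 2,6-lutidine (4 equiv), 4 (20 equiv, 1 M), degassed MeCN, 450 nm LEDs, rt; then KF, AcOH, MeOH
Reagents that add atoms: allyl phenyl sulfone, C=CCS(=O)(=O)c1ccccc1 (three allyl groups)
Why: Proposed new method: a threefold photoredox halogen-atom-transfer / SH2′ allylation of an unprotected poly-iodophenol. Excited 4CzIPN oxidises the aminosilane to a silyl radical, which abstracts iodine from each Ar–I; the σ-aryl radical adds to the CH2 terminus of the allyl sulfone and β-fragmentation gives Ar–allyl plus PhSO2•, which the reduced photocatalyst converts to sulfinate to close the cycle. There is no Si–H or amine C–H donor to quench the aryl radical and no base strong enough to form phenoxides, so C2 is not epimerised and no stereocentre is created; incidental O-silyl ethers are cleaved by the KF/AcOH work-up. The closest known chemistry is silyl-radical activation of aryl halides in metallaphotoredox coupling and radical allylation of alkyl halides with allyl sulfones (Keck-type).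

**Step 3**
Reactants: 5, 3′,6,8-triallylnaringenin; 6, 2-methyl-2-butene
Product: 7, (2S)-5,7-dihydroxy-2-[4-hydroxy-3-(3-methylbut-2-enyl)phenyl]-6,8-bis(3-methylbut-2-enyl)chroman-4-one (target)
Conditions: Grubbs II (3 × 3 mol %), 2-methyl-2-butene/CH2Cl2 (1:1), 40 °C, sealed tube
Reagents that add atoms: 2-methyl-2-butene, CC=C(C)C (three =C(CH3)2 units replacing =CH2)
Why: Olefin cross-metathesis exchanges each terminal =CH2 for =CMe2 (no E/Z issue), with the large excess of 2-methyl-2-butene suppressing homodimerisation; the neutral conditions tolerate the free phenols and chelated ketone and do not touch C2, which remains (S).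

## Compound list

1 | (2S)-naringenin | Oc1ccc([C@@H]2CC(=O)c3c(O)cc(O)cc3O2)cc1 | starting material
2 | N-iodosuccinimide | O=C1CCC(=O)N1I | starting material
3 | (2S)-5,7-dihydroxy-2-(4-hydroxy-3-iodophenyl)-6,8-diiodochroman-4-one | Oc1ccc([C@@H]2CC(=O)c3c(O)c(I)c(O)c(I)c3O2)cc1I | intermediate
4 | allyl phenyl sulfone | C=CCS(=O)(=O)c1ccccc1 | starting material
5 | (2S)-6,8-diallyl-2-(3-allyl-4-hydroxyphenyl)-5,7-dihydroxychroman-4-one | C=CCc1cc([C@@H]2CC(=O)c3c(O)c(CC=C)c(O)c(CC=C)c3O2)ccc1O | intermediate
6 | 2-methyl-2-butene | CC=C(C)C | starting material
7 | (2S)-5,7-dihydroxy-2-[4-hydroxy-3-(3-methylbut-2-enyl)phenyl]-6,8-bis(3-methylbut-2-enyl)chroman-4-one | CC(C)=CCc1cc([C@@H]2CC(=O)c3c(O)c(CC=C(C)C)c(O)c(CC=C(C)C)c3O2)ccc1O | target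

## Summary

Total steps: 3. Longest linear sequence: 3.

Steps most likely to fail, in order:

1. **Step 2 (proposed new step).** Risks are partial hydrodeiodination, aryl-radical addition to allyl groups already installed (oligomers), and an incomplete third coupling. Fallback (known chemistry): tri-O-acetylate 3, run a Pd(0) Stille coupling with allyltributylstannane (or tributyl(3-methylbut-2-enyl)stannane to give the prenyl groups directly), then remove the acetates with NH4OAc in aqueous MeOH to avoid racemisation.

2. **Step 1.** The risk is over-iodination of the B-ring (3′,5′-diiodide) or an inseparable di/tri/tetra-iodide mixture. Fallback: change the handle to bromine using the mono-ortho-selective NBS / cat. TsOH / MeOH bromination to make the 3′,6,8-tribromide, and activate the stronger C–Br bonds in step 2 by silyl-radical abstraction with (TMS)3SiH and an Ir photocatalyst.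

3. **Step 3.** Risks are Ru–H isomerisation of the o-allylphenols to propenyl arenes or stalled conversion from phenol coordination. Fallback: peracetylate 5 first, run the cross-metathesis on the triacetate (precedented on allyl-flavanones), then deacetylate under the same mild non-basic conditions.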